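The data come from a simulation from invented constants.

Follow one molecule of coupling partner as it enters, and ask at its fork what it meets: starting material or protic impurity.

| flask | starting material | coupling partner | protic impurity | remark | time |
|---|---|---|---|---|---|
| spring | 5 mM | 0.67 equiv (fed, over 25 s) | 5 mM | run made earlier |  |
| dawn | 5 mM | 1.5 equiv (fed, over 25 s) | 5 mM | run made earlier |  |
| flask | 5.0 mM | 1.00 equiv (fed, over 25 s) | 5.00 mM |  | 8.0 min |

| run | time / min | starting material / % | target / % | isomer of the product / % |
|---|---|---|---|---|
| spring | 1.00 | 44.6 | 17.8 | 30.8 |
| spring | 2.00 | 42.6 | 14.8 | 41.8 |
| spring | 3.00 | 42.3 | 14.8 | 42.8 |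
| spring | 4.00 | 42.8 | 14.9 | 42.7 |
| spring | 5.00 | 42.5 | 14.7 | 42.8 |
| spring | 6.00 | 42.2 | 14.7 | 42.7 |
| dawn | 1.00 | 6.7 | 29.8 | 52.6 |
| dawn | 2.00 | 1.7 | 25.5 | 71.5 |
| dawn | 3.00 | 0.7 | 26.2 | 73.6 |
| dawn | 4.00 | 0.6 | 25.6 | 73.8 |
| dawn | 5.00 | 0.1 | 25.7 | 74.3 |
| dawn | 6.00 | 0.5 | 25.7 | 74.3 |

(readings scatter by 0.3 percentage points)

- the state of affairs at 8.0 min: stopped, and by what, or still going (it is still moving / the coupling partner has run out first / forward and back rates have come level / all of the starting material has reacted)
- how much of the starting material has reacted by 8.0 min
- how much target there is at 8.0 min, in percent of the starting material charged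
- how much isomer of the product there is at 8.0 min, in percent of the starting material charged

- the reaction counts as stopped when no species that holds the starting material changes by six tenths of a point or more over the second half of the time

Start with the first instants, when the fork opens. The spring run stopped with 42.5 % starting material, so 57.5 % of the charge had reacted out of 0.67 equiv of partner. The missing 0.0950 equiv is taken here as quenched by the impurity, whose charge equals that of the starting material. Both consumers draw on the same partner, so the logarithm of the impurity fraction left, divided by that of the starting material fraction left, gives 0.117. This reading from the spring run is the quench ratio, a selectivity factor: the rate constant of partner with impurity over that with starting material.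

In the middle, material is hidden. The spring readings sum to 93.2 % at 1.00 min but 99.2 % at 2.00 min, which reads as an unseen intermediate draining into the products.

At the end, target makes up 25.7 % of the products in the dawn run and 25.6 % in the spring run. The spring run stands flat from 3.00 min, earlier than the 8.0 min asked here.

For this flask, the charges are equal and the partner is 1.00 equiv, so once the partner is consumed the fractions of starting material and impurity left must sum to one. Starting material left at 18.1 % satisfies this, since the quench ratio then leaves 81.9 % of the impurity. The reckoning here is therefore that partner is the limiting reagent, with 21.0 % target and 60.9 % isomer. The forecast says that the coupling partner has run out first, with 81.9 % reacted, 21 % target and 60.9 % isomer, and says of target and isomer: “these two equilibrate, whatever the conversion”.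

In the flask the coupling partner has run out first, with 0 % of it left, 82.1 % reacted, 21.1 % target and 61.1 % isomer.

    starting material + coupling partner → intermediate (k = 21.0 /M/s)
    coupling partner + protic impurity → quenched reagent (k = 2.40 /M/s)
    intermediate → target (k = 0.0650 /s)
    target ⇌ isomer of the product (K = 2.90, k = 0.0700 /s)

At 0.417 min, when the feed ended, the flask held 42.9 % of its partner and 26.9 % intermediate. By 4.00 min the partner was down to 0.0424 % and the intermediate to 0.0221 %, with target and isomer already at 21.1 % and 61.0 %. The 17.9 % of starting material left, raised to the quench ratio, gives 81.8 %, and the flask holds 82 % of its impurity. The neighbour charged with 0.400 equiv of partner ended with 64.8 % starting material; that fraction raised to the quench ratio gives 95.1 %, and the protic impurity left in that neighbour stands at 95.2 %.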